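**Reading time.** I read at 30 d, so the question for each target molecule is whether it lasts that long.

| setting | blue | teal | green | epsilon | gamma | delta |
|---|---|---|---|---|---|---|
| substrate | 0.050 M | 0.025 M | 0.10 M | 0.050 M | 0.050 M (fed, over 12 d) | 0.050 M |
| partner | 0.050 M | 0.050 M | 0.050 M | 0.0500 M | 0.0500 M | 0.0500 M (fed, over 12 d) |
| remark | run made earlier | run made earlier | run made earlier | everything together at the start | all else is in the flask from the start; the feed brings no volume worth counting | all else is in the flask from the start; the feed brings no volume worth counting |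
| time |  |  |  | 30 d | 30 d | 30 d |

| run | time / d | target / % | substrate / % |
|---|---|---|---|
| blue | 1.25 | 9.1 | 49.4 |
| blue | 2.00 | 15.2 | 45.6 |
| blue | 3.00 | 21.6 | 41.1 |
| blue | 5.00 | 27.9 | 34.4 |
| blue | 8.00 | 28.9 | 30.0 |
| blue | 12.0 | 26.9 | 27.4 |
| blue | 20.0 | 13.4 | 26.6 |
| teal | 3.00 | 23.7 | 39.2 |
| teal | 4.00 | 28.1 | 34.4 |
| teal | 6.00 | 28.0 | 29.8 |
| teal | 10.0 | 23.0 | 24.4 |
| teal | 15.0 | 14.5 | 22.8 |
| teal | 25.0 | 4.9 | 21.9 |
| teal | 40.0 | 0.4 | 19.9 |
| green | 5.00 | 24.6 | 37.5 |
| green | 10.0 | 25.4 | 33.3 |
| green | 15.0 | 21.8 | 32.7 |
| green | 20.0 | 17.5 | 32.9 |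
| green | 25.0 | 12.7 | 33.0 |
| green | 30.0 | 8.0 | 32.9 |
| green | 40.0 | 2.2 | 33.1 |

(scatter of a reading: 0.5 percentage points)

- the flask with the highest amount of target, in percent of the substrate charged ("all alike" if they lie within 1.5 percentage points) (epsilon / gamma / delta / all alike)
- final target, as a percentage of the substrate charged, in epsilon
- final target, as a percentage of the substrate charged, in gamma
- final target, as a percentage of the substrate charged, in delta

- the numbers in the tables scatter by 0.5 percentage points (one standard deviation)
- a reading or a percentage of target counts all its forms, free or not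

**Tail constant.** Green's target falls in a nearly straight line, then bends: from 30.0 d to 40.0 d it goes from 8.0% to 2.2%. I read this as first-order loss with k = 0.129 d⁻¹, the chance per day that a target molecule on this tail is lost. A wait Δt then leaves the share exp(−kΔt), and the half-life is 5.37 d.

**Changing nothing.** Epsilon repeats blue, whose substrate barely moves late on, 27.4% at 12.0 d and 26.6% at 20.0 d. Blue's last target, 6.70 mM, stands below the 8.00 mM at which I start green's tail, so I carry blue's 13.4% to the reading and get 3.69%.

**Feeding partner.** I take delta's making to move later by 6.00 d, the mean time of the feed. Each molecule then waits that much less, and holding the amount made at epsilon's gives 8.00%.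

**Feeding substrate.** I take 5.00 d as partner's working time, since blue's substrate is down to 34.4% by then, and gamma's feed has brought 41.7% of its charge by that time. The highest readings of teal, blue and green are 28.1%, 28.9% and 25.4% of their charges, so I scale gamma's target with that share, leave its shorter wait out and get 1.54%. My order puts delta first.

**The forecast.** The forecast also picks delta, with 3.2%, 1.5% and 9% for epsilon, gamma and delta, saying that feeding partner “keeps the active species fresh”.

**The flasks.** Epsilon gives 3.60%, gamma 1.09% and delta 10.4%, so delta leads.

    2 second intermediate → homo product (k = 2.80 × 10⁻⁴ M⁻¹ s⁻¹)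
    crystals ⇌ target, rate k2*(cs2 - [target]) while solid is left; crystals form when [target] > cs2 (solubility = 6.90 mM, k = 0.00120 s⁻¹)
    target → over-reaction product (k = 1.60 × 10⁻⁶ s⁻¹)
    partner → second intermediate (k = 5.60 × 10⁻⁶ s⁻¹)
    partner + target ⇌ idle adduct, settled at all times (K = 17.0 M⁻¹)
    substrate ⇌ open intermediate (K = 0.930, k = 2.10 × 10⁻⁵ s⁻¹)
    open intermediate + second intermediate → target (k = 2.40 × 10⁻⁴ M⁻¹ s⁻¹)

**Gamma's fork.** Carrying gamma's 7.39% from 15.0 d with k gives 1.07%, and gamma stands at 1.09% at 30.0 d. At 1.44 d in gamma, second intermediate goes to homo product 17 times as fast as it goes to target. In gamma half of the turnover of partner to second intermediate up to 30 d is done by 1.44 d, against 6.31 d for substrate to open intermediate, and partner, the limiting reagent, stands at 0% of its charge at 30.0 d.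

The earlier runs and the new flask were generated by integration with made-up constants, noise included.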